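**Retrosynthetic overview**
1. All skeletal atoms come from three para-anisyl building blocks: keto acid 1, nitroalkene 2 and aminoketone salt 3.
2. Key disconnection: pyrrole C3–C4 (target C8–C7). Nitroalkene 2 acts as the α-cation (enolonium-type) equivalent of 4-methoxyphenylacetaldehyde and is attacked by the enolate carbon of dianion 4, giving nitro keto acid 5.
3. Pyrrole ring first, in the same flask: the amine of 3 condenses with the keto group (imine 6) and closes onto the nitro-bearing carbon with loss of HNO, giving N-phenacyl pyrrole acid 7.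
4. Oxazinone ring second: dehydrative enol-lactonisation through mixed anhydride 8 to trimethyl ether 9.
5. Last: threefold O-demethylation through aryl borate 10 to the target 11.

Assumption: the target (lukianol A) has no stereocentre and no stereogenic double bond, so there is no enantiomer to select. Intermediates 5 and 6 carry two transient stereocentres (racemic diastereomer mixture) that are erased on aromatisation.

**Step 1**
Reactants: 1 3-(4-methoxyphenyl)-2-oxopropanoic acid; 2 (E)-1-methoxy-4-(2-nitroethenyl)benzene; 3 2-amino-1-(4-methoxyphenyl)ethan-1-one hydrochloride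
Product: 7 1-[2-(4-methoxyphenyl)-2-oxoethyl]-3,4-bis(4-methoxyphenyl)-1H-pyrrole-2-carboxylic acid, via dilithium enolate 4 (not isolated), via nitro keto acid 5 (not isolated), via imine 6 (not isolated)
Conditions: LiN(SiMe3)2 (2.1 equiv), THF, −78 °C; add 2, −78 → −20 °C; then AcOH (10 equiv), 3 (1.3 equiv), EtOH, 70 °C
Reagents that add atoms: none
Why: Proposed new method: the aryl-conjugated enolate carbon of dianion 4 adds at low temperature to the β-carbon of nitroalkene 2 (lithium-enolate nitro-Michael addition), so that 2 serves as an α-cation equivalent of an arylacetaldehyde and the new bond links two carbons that are each α to a carbonyl-level carbon; after buffering with AcOH the amine condenses with the α-keto acid to imine/enamine 6, whose nitrogen attacks the aci-nitro carbon in a five-membered interrupted-Nef closure and aromatises with loss of water and HNO (which ends as N2O), the closest known reaction types being the Grob–Camenzind enamine–nitroalkene pyrrole synthesis and the ammonium-acetate cyclisation of γ-nitro ketones; the two transient stereocentres of 5 are destroyed.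

**Step 2**
Reactants: 7 1-[2-(4-methoxyphenyl)-2-oxoethyl]-3,4-bis(4-methoxyphenyl)-1H-pyrrole-2-carboxylic acid
Product: 9 3,7,8-tris(4-methoxyphenyl)-1H-pyrrolo[2,1-c][1,4]oxazin-1-one (lukianol A trimethyl ether), via mixed anhydride 8 (not isolated)
Conditions: Ac2O, NaOAc (1.5 equiv), 110 °C
Reagents that add atoms: none
Why: Ac2O converts the acid into mixed anhydride 8 and NaOAc enolises the aryl ketone, whose enol oxygen closes the six-membered ring by intramolecular O-acylation (dehydrative enol-lactonisation of an N-phenacyl pyrrole-2-carboxylic acid), C-acylation being excluded because it would need a four-membered ring; no stereocentre is involved.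

**Step 3**
Reactants: 9 3,7,8-tris(4-methoxyphenyl)-1H-pyrrolo[2,1-c][1,4]oxazin-1-one
Product: 11 3,7,8-tris(4-hydroxyphenyl)-1H-pyrrolo[2,1-c][1,4]oxazin-1-one (lukianol A; target), via aryl borate 10 (not isolated)
Conditions: BBr3 (6 equiv), CH2Cl2, −78 °C → rt; then H2O
Reagents that add atoms: none
Why: BBr3 cleaves the three aryl methyl ethers by Lewis acid complexation and bromide SN2 attack at methyl (Lewis-acid ether cleavage), the pyrrole-conjugated enol lactone is a poor electrophile and survives, and water hydrolyses borate 10 to the phenols; no stereocentre is involved.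

**Compound list**
1 | 3-(4-methoxyphenyl)-2-oxopropanoic acid (4-methoxyphenylpyruvic acid) | COc1ccc(CC(=O)C(=O)O)cc1 | starting material
2 | (E)-1-methoxy-4-(2-nitroethenyl)benzene (trans-4-methoxy-β-nitrostyrene) | COc1ccc(/C=C/[N+](=O)[O-])cc1 | starting material
3 | 2-amino-1-(4-methoxyphenyl)ethan-1-one hydrochloride | COc1ccc(cc1)C(=O)CN.Cl | starting material
4 | dilithium (Z)-enolate-carboxylate of 1 (dilithium 3-(4-methoxyphenyl)-2-oxidoprop-2-enoate) | COc1ccc(/C=C(\[O-])C(=O)[O-])cc1.[Li+].[Li+] | intermediate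
5 | 3,4-bis(4-methoxyphenyl)-5-nitro-2-oxopentanoic acid (formed as its dilithium nitronate-carboxylate, protonated by AcOH; racemic diastereomer mixture) | COc1ccc(cc1)C(C[N+](=O)[O-])C(c1ccc(OC)cc1)C(=O)C(=O)O | intermediate
6 | 2-{[2-(4-methoxyphenyl)-2-oxoethyl]imino}-3,4-bis(4-methoxyphenyl)-5-nitropentanoic acid (in equilibrium with its enamine; racemic diastereomer mixture) | COc1ccc(cc1)C(C[N+](=O)[O-])C(c1ccc(OC)cc1)C(=NCC(=O)c1ccc(OC)cc1)C(=O)O | intermediate
7 | 1-[2-(4-methoxyphenyl)-2-oxoethyl]-3,4-bis(4-methoxyphenyl)-1H-pyrrole-2-carboxylic acid | COc1ccc(cc1)C(=O)Cn1cc(-c2ccc(OC)cc2)c(-c2ccc(OC)cc2)c1C(=O)O | intermediate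
8 | acetic 1-[2-(4-methoxyphenyl)-2-oxoethyl]-3,4-bis(4-methoxyphenyl)-1H-pyrrole-2-carboxylic anhydride | COc1ccc(cc1)C(=O)Cn1cc(-c2ccc(OC)cc2)c(-c2ccc(OC)cc2)c1C(=O)OC(C)=O | intermediate
9 | 3,7,8-tris(4-methoxyphenyl)-1H-pyrrolo[2,1-c][1,4]oxazin-1-one | COc1ccc(cc1)-c1cn2cc(-c3ccc(OC)cc3)c(-c3ccc(OC)cc3)c2c(=O)o1 | intermediate
10 | 3,7,8-tris{4-[(dibromoboranyl)oxy]phenyl}-1H-pyrrolo[2,1-c][1,4]oxazin-1-one (idealised aryl borate) | O=c1oc(-c2ccc(OB(Br)Br)cc2)cn2cc(-c3ccc(OB(Br)Br)cc3)c(-c3ccc(OB(Br)Br)cc3)c12 | intermediate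
11 | 3,7,8-tris(4-hydroxyphenyl)-1H-pyrrolo[2,1-c][1,4]oxazin-1-one (lukianol A) | O=c1oc(-c2ccc(O)cc2)cn2cc(-c3ccc(O)cc3)c(-c3ccc(O)cc3)c12 | target

**Totals**
Total step count: 3. Longest linear sequence: 3 steps (step 1 is a convergent three-component step).

**Steps most likely to fail, with fallbacks**

Step 1 (highest risk). The direct amine closure onto the nitro carbon of an α-keto acid is untested. Possible problems are oligomerisation of 2, decarboxylation of imino acid 6, and self-condensation of free 3.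
Fallback, setting out from 1 (with 3) and coming back at 9: form dianion 4 as before but add only 0.5 equiv I2 (THF, −78 °C → rt). Half of the enolate is iodinated to lithium 3-iodo-3-(4-methoxyphenyl)-2-oxopropanoate F1, which is alkylated at once by the other half to give, after acidic work-up, 3,4-bis(4-methoxyphenyl)-2,5-dioxohexanedioic acid F2 (oxidative enolate homocoupling). Paal–Knorr condensation of the 1,4-diketone with 3 (NaOAc, AcOH, EtOH, rt → 50 °C) gives 1-[2-(4-methoxyphenyl)-2-oxoethyl]-3,4-bis(4-methoxyphenyl)-1H-pyrrole-2,5-dicarboxylic acid F3. Ac2O/NaOAc closes one carboxyl onto the ketone enol to give 3,7,8-tris(4-methoxyphenyl)-1-oxo-1H-pyrrolo[2,1-c][1,4]oxazine-6-carboxylic acid F4. Thermal decarboxylation of the remaining pyrrole α-carboxylic acid (Cu2O, quinoline, 200 °C) gives 9, bypassing 7 and step 2.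

Step 2. Hot Ac2O could decarboxylate the pyrrole-2-carboxylic acid before the ring closes, or give enol acetate by-products.
Fallback, setting out from 7 and coming back at 9: replace the thermal anhydride dehydration by a two-stage route through a discrete acyl halide. Treat 7 with (COCl)2 and catalytic DMF (CH2Cl2, 0 °C) to give 1-[2-(4-methoxyphenyl)-2-oxoethyl]-3,4-bis(4-methoxyphenyl)-1H-pyrrole-2-carbonyl chloride F5. Then add Et3N (CH2Cl2, 0 °C) so that the ketone enolate is O-acylated intramolecularly, giving 9 at or below room temperature.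

Step 3. BBr3 (with the HBr it releases) could open or brominate the enol lactone, or leave partly methylated material.
Fallback, setting out from 7 and coming back at 11: reverse the order of the last two operations and change the group removed last. BBr3 (CH2Cl2, −78 °C → rt; H2O) on 7 gives 1-[2-(4-hydroxyphenyl)-2-oxoethyl]-3,4-bis(4-hydroxyphenyl)-1H-pyrrole-2-carboxylic acid F6, with no lactone present to be attacked. Ac2O/NaOAc (110 °C) then closes the lactone and acetylates the phenols, giving (1-oxo-1H-pyrrolo[2,1-c][1,4]oxazine-3,7,8-triyl)tris(benzene-4,1-diyl) triacetate F7 (lukianol A triacetate). Mild selective cleavage of the aryl acetates (NH4OAc, MeOH, rt) gives 11.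

**Further compounds**
F1 | step 1 | lithium 3-iodo-3-(4-methoxyphenyl)-2-oxopropanoate | COc1ccc(cc1)C(I)C(=O)C(=O)[O-].[Li+]
F2 | step 1 | 3,4-bis(4-methoxyphenyl)-2,5-dioxohexanedioic acid (diastereomer mixture) | COc1ccc(cc1)C(C(=O)C(=O)O)C(c1ccc(OC)cc1)C(=O)C(=O)O
F3 | step 1 | 1-[2-(4-methoxyphenyl)-2-oxoethyl]-3,4-bis(4-methoxyphenyl)-1H-pyrrole-2,5-dicarboxylic acid | COc1ccc(cc1)C(=O)Cn1c(C(=O)O)c(-c2ccc(OC)cc2)c(-c2ccc(OC)cc2)c1C(=O)O
F4 | step 1 | 3,7,8-tris(4-methoxyphenyl)-1-oxo-1H-pyrrolo[2,1-c][1,4]oxazine-6-carboxylic acid | COc1ccc(cc1)-c1cn2c(C(=O)O)c(-c3ccc(OC)cc3)c(-c3ccc(OC)cc3)c2c(=O)o1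
F5 | step 2 | 1-[2-(4-methoxyphenyl)-2-oxoethyl]-3,4-bis(4-methoxyphenyl)-1H-pyrrole-2-carbonyl chloride | COc1ccc(cc1)C(=O)Cn1cc(-c2ccc(OC)cc2)c(-c2ccc(OC)cc2)c1C(=O)Cl
F6 | step 3 | 1-[2-(4-hydroxyphenyl)-2-oxoethyl]-3,4-bis(4-hydroxyphenyl)-1H-pyrrole-2-carboxylic acid | O=C(Cn1cc(-c2ccc(O)cc2)c(-c2ccc(O)cc2)c1C(=O)O)c1ccc(O)cc1
F7 | step 3 | (1-oxo-1H-pyrrolo[2,1-c][1,4]oxazine-3,7,8-triyl)tris(benzene-4,1-diyl) triacetate | CC(=O)Oc1ccc(cc1)-c1cn2cc(-c3ccc(OC(C)=O)cc3)c(-c3ccc(OC(C)=O)cc3)c2c(=O)o1
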